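Numbering used below: C1 lactone C=O, C2 lactone CH2, C3 hemiketal carbon, C4 ring-fusion C(Me)–O, C5 ring CH2, C6 C(Me)–OO, C8 side-chain CH(Me), C12=C13 alkene.
**Enabling feature:** C3 of the 1,2-dioxane is a peroxy-hemiketal, that is, a masked ketone flanked by C2 and C4. The fused γ-lactone is therefore a 5,5-disubstituted tetronic acid, and its O–C1(=O) unit is CO2 laid across the α carbon (C2, enolate) and the α′ carbon (C4, tertiary chloride) of that ketone.
**Cuts:** C3–OO (hemiketal); then C1–C2 and O–C4 together (CO2 out); C4–Cl (decarboxylative chlorination); C4–C5 (reductive Knoevenagel); C6–OO (epoxide perhydrolysis); C5–C6 (methylene transfer); C8–Me (conjugate addition); C12–Me and C13–benzyl (carboalumination/coupling).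
**Forward:** the chain is grown linearly from hex-5-yn-1-ol. Both rings arise last, in one flask: first the lactone, then the 1,2-dioxane.
**Stereochemistry:** E-alkene from syn-carboalumination; C8 from Cu/Josiphos conjugate addition; C6 from catalytic asymmetric Corey–Chaykovsky epoxidation, then invertive perhydrolysis; C4 from chiral-amine chlorination, then invertive lactonisation; C3 relayed from C4 by the cis ring fusion.

Key step: step 14

Assumption: the catalyst antipodes named in steps 4 and 5 are those taken to give the drawn configurations; if the sense of induction is the reverse, the mirror-image catalyst is used.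
Assumption: hydroperoxy tetronic acid 23 rests as its bicyclic peroxy-hemiketal 24, the form in which the target is defined.

Step 1
Reactants: 1 hex-5-yn-1-ol; 2 benzyl bromide
Product: 4 (5E)-5-methyl-7-phenylhept-5-en-1-ol, via alkenylalane 3 (not isolated)
Conditions: Me3Al (3 equiv), Cp2ZrCl2 (0.25 equiv), CH2Cl2, 0 °C to rt; then 2, Pd(PPh3)4 (5 mol %), THF, rt; aq potassium sodium tartrate
Reagents that add atoms: trimethylaluminium, C[Al](C)C
Why: Zr-catalysed carboalumination adds Me and Al syn with Al on the terminal carbon, and the Negishi-type Pd coupling of the alkenylalane with the benzyl halide keeps the geometry, so the E-trisubstituted alkene is fixed at the outset.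

Step 2
Reactants: 4 (5E)-5-methyl-7-phenylhept-5-en-1-ol
Product: 5 (5E)-5-methyl-7-phenylhept-5-enal
Conditions: TEMPO (10 mol %), PhI(OAc)2 (1.1 equiv), CH2Cl2, rt
Reagents that add atoms: none
Why: The oxoammonium (TEMPO) oxidation of a primary alcohol stops at the aldehyde and leaves the trisubstituted alkene untouched.

Step 3
Reactants: 5 (5E)-5-methyl-7-phenylhept-5-enal; 6 1-(triphenylphosphoranylidene)propan-2-one
Product: 7 (3E,8E)-8-methyl-10-phenyldeca-3,8-dien-2-one
Conditions: CH2Cl2, 40 °C
Reagents that add atoms: none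
Why: The Wittig olefination with a stabilised ylide should give the E-enone needed for the conjugate addition.

Step 4
Reactants: 7 (3E,8E)-8-methyl-10-phenyldeca-3,8-dien-2-one
Product: 8 (4R,8E)-4,8-dimethyl-10-phenyldec-8-en-2-one
Conditions: MeMgBr (1.2 equiv), CuBr·SMe2 (5 mol %), (R,Sp)-Josiphos (6 mol %), t-BuOMe, −75 °C; aq NH4Cl
Reagents that add atoms: methylmagnesium bromide, C[Mg]Br
Why: In this Cu(I)/ferrocenyl-diphosphine-catalysed enantioselective conjugate addition of a Grignard reagent to an acyclic enone, the ligand shields one enone face and sets C8 as R, while the isolated alkene is inert.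

Step 5
Reactants: 8 (4R,8E)-4,8-dimethyl-10-phenyldec-8-en-2-one
Product: 9 (2S)-2-[(2R,6E)-2,6-dimethyl-8-phenyloct-6-en-1-yl]-2-methyloxirane
Conditions: Me3S(O)I, NaH, THF; (S)-La–Li3–tris(binaphthoxide) (5 mol %), tris(2,4,6-trimethoxyphenyl)phosphine oxide (5 mol %), MS 5 Å, THF, rt
Reagents that add atoms: trimethylsulfoxonium iodide, C[S+](C)(C)=O.[I-]
Why: In this catalytic asymmetric Corey–Chaykovsky epoxidation of a methyl ketone, the heterobimetallic complex binds ketone and ylide and tells Me from CH2R, so the C6–O centre (S) is set under catalyst control and C5 is added.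

Step 6
Reactants: 9 (2S)-2-[(2R,6E)-2,6-dimethyl-8-phenyloct-6-en-1-yl]-2-methyloxirane
Product: 10 (2R,4R,8E)-2-hydroperoxy-2,4,8-trimethyl-10-phenyldec-8-en-1-ol
Conditions: anhydrous ethereal H2O2 (excess), phosphomolybdic acid (3 mol %), Et2O, 0 °C to rt
Reagents that add atoms: hydrogen peroxide, OO
Why: In the phosphomolybdic-acid-catalysed perhydrolysis of a 2,2-disubstituted epoxide, H2O2 attacks the activated ring at the tertiary carbon from the rear (borderline SN2), so C6 is inverted to the R-hydroperoxide and C5 is released as the primary alcohol.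

Step 7
Reactants: 10 (2R,4R,8E)-2-hydroperoxy-2,4,8-trimethyl-10-phenyldec-8-en-1-ol
Product: 11 (2R,4R,8E)-2-[(2-methoxypropan-2-yl)peroxy]-2,4,8-trimethyl-10-phenyldec-8-en-1-ol
Conditions: 2-methoxypropene (1.05 equiv), PPTS (2 mol %), CH2Cl2, −20 °C, short contact; Et3N quench
Reagents that add atoms: 2-methoxypropene, C=C(C)OC
Why: In this acid-catalysed perketal formation the α-effect OOH adds to the enol ether ahead of the neopentyl-type alcohol, and the low temperature and early quench should suppress the slower transketalisation to a 1,2,4-trioxane.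

Step 8
Reactants: 11 (2R,4R,8E)-2-[(2-methoxypropan-2-yl)peroxy]-2,4,8-trimethyl-10-phenyldec-8-en-1-ol
Product: 12 (2R,4R,8E)-2-[(2-methoxypropan-2-yl)peroxy]-2,4,8-trimethyl-10-phenyldec-8-enal
Conditions: Dess–Martin periodinane, pyridine, CH2Cl2, 0 °C
Reagents that add atoms: none
Why: The buffered Dess–Martin oxidation handles hindered primary alcohols, spares perketal, O–O bond and alkene, and gives an aldehyde without an α-hydrogen, so C6 cannot epimerise.

Step 9
Reactants: 13 2,2,6-trimethyl-4H-1,3-dioxin-4-one; 14 2-(trimethylsilyl)ethanol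
Product: 15 2-(trimethylsilyl)ethyl 3-oxobutanoate
Conditions: toluene, reflux
Reagents that add atoms: none
Why: Thermal retro-[4+2] of the dioxinone releases acetylketene, which the alcohol traps (acetoacetylation).

Step 10
Reactants: 12 (2R,4R,8E)-2-[(2-methoxypropan-2-yl)peroxy]-2,4,8-trimethyl-10-phenyldec-8-enal; 15 2-(trimethylsilyl)ethyl 3-oxobutanoate
Product: 17 2-(trimethylsilyl)ethyl (4R,6R,10E)-2-acetyl-4-[(2-methoxypropan-2-yl)peroxy]-4,6,10-trimethyl-12-phenyldodec-10-enoate (both C2 epimers), via alkylidene acetoacetate 16 (not isolated)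
Conditions: L-proline (20 mol %), Hantzsch ester (1.2 equiv), CH2Cl2, rt
Reagents that add atoms: none
Why: This organocatalytic reductive alkylation (Knoevenagel condensation, then Hantzsch-ester conjugate transfer hydrogenation) makes the C4–C5 bond at a neopentyl position without an SN2 step and without reagents that attack O–O, the non-enolisable and inductively activated aldehyde cannot self-condense, and the C4 mixture is erased in step 13.

Step 11
Reactants: 17 2-(trimethylsilyl)ethyl (4R,6R,10E)-2-acetyl-4-[(2-methoxypropan-2-yl)peroxy]-4,6,10-trimethyl-12-phenyldodec-10-enoate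
Product: 18 2-(trimethylsilyl)ethyl (4R,6R,10E)-2-acetyl-4-[(2-methoxypropan-2-yl)peroxy]-2,4,6,10-tetramethyl-12-phenyldodec-10-enoate (both C2 epimers)
Conditions: MeI, K2CO3, acetone, rt
Reagents that add atoms: iodomethane, CI
Why: C-alkylation of the stabilised β-keto ester enolate with the smallest electrophile installs the C4 methyl group, and the configuration formed here does not matter.

Step 12
Reactants: 18 2-(trimethylsilyl)ethyl (4R,6R,10E)-2-acetyl-4-[(2-methoxypropan-2-yl)peroxy]-2,4,6,10-tetramethyl-12-phenyldodec-10-enoate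
Product: 19 (4R,6R,10E)-2-acetyl-4-[(2-methoxypropan-2-yl)peroxy]-2,4,6,10-tetramethyl-12-phenyldodec-10-enoic acid (both C2 epimers)
Conditions: TBAF, THF, 0 °C; cold dilute HCl to pH 3, rapid extraction, used at once
Reagents that add atoms: none
Why: Fluoride-induced fragmentation of the 2-silylethyl ester frees the α,α-disubstituted β-keto acid under non-reductive, essentially neutral conditions that spare the perketal, the peroxide and the alkene.

Step 13
Reactants: 19 (4R,6R,10E)-2-acetyl-4-[(2-methoxypropan-2-yl)peroxy]-2,4,6,10-tetramethyl-12-phenyldodec-10-enoic acid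
Product: 20 (3S,5R,7R,11E)-3-chloro-5-[(2-methoxypropan-2-yl)peroxy]-3,5,7,11-tetramethyl-13-phenyltridec-11-en-2-one
Conditions: N-chlorosuccinimide (1.3 equiv), binaphthyl-based chiral primary amine (10 mol %, the enantiomer that delivers the S-chloride), toluene, 0 °C to rt
Reagents that add atoms: N-chlorosuccinimide, O=C1CCC(=O)N1Cl
Why: In this enantioselective decarboxylative chlorination of a β-keto acid, the amine condenses with the ketone, loss of CO2 gives the C3=C4 enamine regiospecifically from both epimers, and NCS attacks its open face, setting C4 as S under catalyst control.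

Step 14
Reactants: 20 (3S,5R,7R,11E)-3-chloro-5-[(2-methoxypropan-2-yl)peroxy]-3,5,7,11-tetramethyl-13-phenyltridec-11-en-2-one
Product: 24 (3R,4aR,7aR)-7a-hydroxy-3,4a-dimethyl-3-[(2R,6E)-2,6-dimethyl-8-phenyloct-6-en-1-yl]tetrahydrofuro[3,2-c][1,2]dioxin-6-one (target), via β-keto carboxylate 21 (not isolated), via tetronate perketal 22 (not isolated), via hydroperoxy tetronic acid 23 (not isolated)
Conditions: CO2 (1.0 MPa), MTBD (3 equiv), DMF, 25 °C; vent; then 1 M HCl–THF (pH ≈ 2), 0 °C to rt
Reagents that add atoms: carbon dioxide, O=C=O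
Why: Proposed new method: MTBD reversibly deprotonates the only enolisable position (the C2 methyl group, since C4 is fully substituted), the enolate adds to the large excess of CO2 to give β-keto carboxylate 21 (C1–C2 bond), and its carboxylate oxygen displaces chloride at C4 from the rear (O–C4 bond), an irreversible event that pulls the unfavourable carboxylation equilibrium forward and stores the acidic product as the inert tetronate 22. The closest known reaction types are the guanidine/CO2 carboxylation of ketone enolates made productive by an intramolecular O-trap (silver-activated alkynes, including ynones to tetronic acids), the classical closure of γ-halo-acetoacetates to tetronic acids, and the SN2 displacement of enantioenriched tertiary α-chloro ketones by O-, N- and S-nucleophiles with inversion. Ring closures: the lactone forms 5-exo-tet (chloride leaves outside the ring), and after acidic loss of the perketal the C6–OOH adds 6-exo-trig to the C3 carbonyl of the keto tautomer of 23 to close the 1,2-dioxane. Stereocontrol: C4 becomes R by inversion of the S-chloride, C3 is fixed by C4 because a five-membered lactone can only be cis-fused to the dioxane (hemiketal OH axial, anomerically favoured), and C6 and C8 are spectators. Selectivity needed: carboxylation and lactonisation must outrun Favorskii closure (C2 on C4), ionisation to an oxyallyl cation, E2 loss of HCl and enolate attack on the peroxide oxygen, which is served by the high CO2 pressure, the non-nucleophilic base, room temperature, the α-carbonyl group that retards ionisation, and the doubly tertiary, hindered perketal.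

Compound list
1 | hex-5-yn-1-ol | C#CCCCCO | starting material
2 | benzyl bromide | BrCc1ccccc1 | starting material
3 | (E)-alkenylalane, [(1E)-6-(dimethylalumanyloxy)-2-methylhex-1-en-1-yl]dimethylalumane | C/C(=C\[Al](C)C)CCCCO[Al](C)C | intermediate
4 | (5E)-5-methyl-7-phenylhept-5-en-1-ol | C/C(=C\Cc1ccccc1)CCCCO | intermediate
5 | (5E)-5-methyl-7-phenylhept-5-enal | C/C(=C\Cc1ccccc1)CCCC=O | intermediate
6 | 1-(triphenylphosphoranylidene)propan-2-one | CC(=O)C=P(c1ccccc1)(c1ccccc1)c1ccccc1 | starting material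
7 | (3E,8E)-8-methyl-10-phenyldeca-3,8-dien-2-one | C/C(=C\Cc1ccccc1)CCC/C=C/C(C)=O | intermediate
8 | (4R,8E)-4,8-dimethyl-10-phenyldec-8-en-2-one | C/C(=C\Cc1ccccc1)CCC[C@@H](C)CC(C)=O | intermediate
9 | (2S)-2-[(2R,6E)-2,6-dimethyl-8-phenyloct-6-en-1-yl]-2-methyloxirane | C/C(=C\Cc1ccccc1)CCC[C@@H](C)C[C@@]1(C)CO1 | intermediate
10 | (2R,4R,8E)-2-hydroperoxy-2,4,8-trimethyl-10-phenyldec-8-en-1-ol | C/C(=C\Cc1ccccc1)CCC[C@@H](C)C[C@](C)(CO)OO | intermediate
11 | (2R,4R,8E)-2-[(2-methoxypropan-2-yl)peroxy]-2,4,8-trimethyl-10-phenyldec-8-en-1-ol | C/C(=C\Cc1ccccc1)CCC[C@@H](C)C[C@](C)(CO)OOC(C)(C)OC | intermediate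
12 | (2R,4R,8E)-2-[(2-methoxypropan-2-yl)peroxy]-2,4,8-trimethyl-10-phenyldec-8-enal | C/C(=C\Cc1ccccc1)CCC[C@@H](C)C[C@](C)(C=O)OOC(C)(C)OC | intermediate
13 | 2,2,6-trimethyl-4H-1,3-dioxin-4-one | CC1=CC(=O)OC(C)(C)O1 | starting material
14 | 2-(trimethylsilyl)ethanol | C[Si](C)(C)CCO | starting material
15 | 2-(trimethylsilyl)ethyl 3-oxobutanoate | CC(=O)CC(=O)OCC[Si](C)(C)C | intermediate
16 | alkylidene acetoacetate, 2-(trimethylsilyl)ethyl (4R,6R,10E)-2-acetyl-4-[(2-methoxypropan-2-yl)peroxy]-4,6,10-trimethyl-12-phenyldodeca-2,10-dienoate (C2=C3 E/Z mixture) | C/C(=C\Cc1ccccc1)CCC[C@@H](C)C[C@](C)(C=C(C(C)=O)C(=O)OCC[Si](C)(C)C)OOC(C)(C)OC | intermediate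
17 | 2-(trimethylsilyl)ethyl (4R,6R,10E)-2-acetyl-4-[(2-methoxypropan-2-yl)peroxy]-4,6,10-trimethyl-12-phenyldodec-10-enoate (both C2 epimers) | C/C(=C\Cc1ccccc1)CCC[C@@H](C)C[C@](C)(CC(C(C)=O)C(=O)OCC[Si](C)(C)C)OOC(C)(C)OC | intermediate
18 | 2-(trimethylsilyl)ethyl (4R,6R,10E)-2-acetyl-4-[(2-methoxypropan-2-yl)peroxy]-2,4,6,10-tetramethyl-12-phenyldodec-10-enoate (both C2 epimers) | C/C(=C\Cc1ccccc1)CCC[C@@H](C)C[C@](C)(CC(C)(C(C)=O)C(=O)OCC[Si](C)(C)C)OOC(C)(C)OC | intermediate
19 | (4R,6R,10E)-2-acetyl-4-[(2-methoxypropan-2-yl)peroxy]-2,4,6,10-tetramethyl-12-phenyldodec-10-enoic acid (both C2 epimers) | C/C(=C\Cc1ccccc1)CCC[C@@H](C)C[C@](C)(CC(C)(C(C)=O)C(=O)O)OOC(C)(C)OC | intermediate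
20 | (3S,5R,7R,11E)-3-chloro-5-[(2-methoxypropan-2-yl)peroxy]-3,5,7,11-tetramethyl-13-phenyltridec-11-en-2-one | C/C(=C\Cc1ccccc1)CCC[C@@H](C)C[C@](C)(C[C@](C)(Cl)C(C)=O)OOC(C)(C)OC | intermediate
21 | (4S,6R,8R,12E)-4-chloro-6-[(2-methoxypropan-2-yl)peroxy]-4,6,8,12-tetramethyl-3-oxo-14-phenyltetradec-12-enoate (anion) | C/C(=C\Cc1ccccc1)CCC[C@@H](C)C[C@](C)(C[C@](C)(Cl)C(=O)CC(=O)[O-])OOC(C)(C)OC | intermediate
22 | (5R)-5-{(2R,4R,8E)-2-[(2-methoxypropan-2-yl)peroxy]-2,4,8-trimethyl-10-phenyldec-8-en-1-yl}-5-methyl-2-oxo-2,5-dihydrofuran-4-olate (tetronate anion) | C/C(=C\Cc1ccccc1)CCC[C@@H](C)C[C@](C)(C[C@@]1(C)OC(=O)C=C1[O-])OOC(C)(C)OC | intermediate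
23 | (5R)-4-hydroxy-5-[(2R,4R,8E)-2-hydroperoxy-2,4,8-trimethyl-10-phenyldec-8-en-1-yl]-5-methylfuran-2(5H)-one | C/C(=C\Cc1ccccc1)CCC[C@@H](C)C[C@](C)(C[C@@]1(C)OC(=O)C=C1O)OO | intermediate
24 | (3R,4aR,7aR)-7a-hydroxy-3,4a-dimethyl-3-[(2R,6E)-2,6-dimethyl-8-phenyloct-6-en-1-yl]tetrahydrofuro[3,2-c][1,2]dioxin-6-one | C/C(=C\Cc1ccccc1)CCC[C@@H](C)C[C@]1(C)C[C@@]2(C)OC(=O)C[C@@]2(O)OO1 | target

Total step count: 14. Longest linear sequence: 13 (steps 1–8 and 10–14, from hex-5-yn-1-ol).

Steps most likely to fail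

**Step 14 (labelled step).**
- What may go wrong: the enolate may close on C4 (Favorskii pathway). The chloride may ionise, so that the configuration at C4 leaks away. HCl may be lost by elimination before CO2 is captured.
- Fallback (known chemistry, different order of bond formation): it sets out from 20 and returns at 22.
- The chloride is displaced with aqueous Bu4NOH in THF at 0 °C, an SN2 reaction of a tertiary α-chloro ketone with inversion. This gives the (3R)-α-hydroxy ketone F1.
- Claisen-type C-methoxycarbonylation of its methyl ketone with dimethyl carbonate and KOt-Bu in THF gives the γ-hydroxy β-keto ester F2. F2 lactonises in the flask to tetronate 22, and the acidic work-up of step 14 then leads through 23 to 24.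

**Step 13.**
- What may go wrong: facial discrimination may be poor on an acyclic, tetrasubstituted enamine that can exist as E/Z isomers. The enamine may also drift to the C2 side, followed by chlorination of the methyl group.
- Fallback (stoichiometric reagent control, with an oxygen leaving group): it sets out from 18 and returns at 22.
- Fluoride-triggered decarboxylation of the silylethyl ester gives the tetrasubstituted ammonium enolate regiospecifically. This enolate is hydroxylated with an enantiopure (camphorylsulfonyl)oxaziridine (Davis oxidation) to the (3S)-α-hydroxy ketone F3.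
- MsCl/Et3N (sulfene pathway) converts F3 into the tertiary α-keto mesylate F4.
- F4 takes the place of 20 under the conditions of step 14 and passes through the mesyloxy β-keto carboxylate F5 to tetronate 22.

**Step 6.**
- What may go wrong: partial ionisation at the tertiary carbon may erode the configuration at C6. A molybdenum-peroxo species may also transfer oxygen to the side-chain alkene.
- Fallback (a four-membered ring as the electrophile, then removal of one carbon): it sets out from 9 and returns at 12.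
- Ring expansion of the epoxide with dimethyloxosulfonium methylide (t-BuOK, t-BuOH, warm) gives the 2,2-disubstituted oxetane F6 with the C6–O bond untouched.
- TMSOTf-promoted opening with ethereal H2O2 inverts C6 and gives the 3-hydroperoxy alcohol F7.
- Perketal formation with 2-methoxypropene gives F8, and Dess–Martin oxidation gives the aldehyde F9.
- Condensation with morpholine gives the enamine F10, whose C=C bond is cleaved with NaIO4 to aldehyde 12.

Further compounds
F1 | step 14 | (3R,5R,7R,11E)-3-hydroxy-5-[(2-methoxypropan-2-yl)peroxy]-3,5,7,11-tetramethyl-13-phenyltridec-11-en-2-one | C/C(=C\Cc1ccccc1)CCC[C@@H](C)C[C@](C)(C[C@@](C)(O)C(C)=O)OOC(C)(C)OC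
F2 | step 14 | methyl (4R,6R,8R,12E)-4-hydroxy-6-[(2-methoxypropan-2-yl)peroxy]-4,6,8,12-tetramethyl-3-oxo-14-phenyltetradec-12-enoate | C/C(=C\Cc1ccccc1)CCC[C@@H](C)C[C@](C)(C[C@@](C)(O)C(=O)CC(=O)OC)OOC(C)(C)OC
F3 | step 13 | (3S,5R,7R,11E)-3-hydroxy-5-[(2-methoxypropan-2-yl)peroxy]-3,5,7,11-tetramethyl-13-phenyltridec-11-en-2-one | C/C(=C\Cc1ccccc1)CCC[C@@H](C)C[C@](C)(C[C@](C)(O)C(C)=O)OOC(C)(C)OC
F4 | step 13 | (3S,5R,7R,11E)-5-[(2-methoxypropan-2-yl)peroxy]-3,5,7,11-tetramethyl-2-oxo-13-phenyltridec-11-en-3-yl methanesulfonate | C/C(=C\Cc1ccccc1)CCC[C@@H](C)C[C@](C)(C[C@](C)(OS(C)(=O)=O)C(C)=O)OOC(C)(C)OC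
F5 | step 13 | (4S,6R,8R,12E)-4-(methanesulfonyloxy)-6-[(2-methoxypropan-2-yl)peroxy]-4,6,8,12-tetramethyl-3-oxo-14-phenyltetradec-12-enoate (anion) | C/C(=C\Cc1ccccc1)CCC[C@@H](C)C[C@](C)(C[C@](C)(OS(C)(=O)=O)C(=O)CC(=O)[O-])OOC(C)(C)OC
F6 | step 6 | (2S)-2-[(2R,6E)-2,6-dimethyl-8-phenyloct-6-en-1-yl]-2-methyloxetane | C/C(=C\Cc1ccccc1)CCC[C@@H](C)C[C@@]1(C)CCO1
F7 | step 6 | (3R,5R,9E)-3-hydroperoxy-3,5,9-trimethyl-11-phenylundec-9-en-1-ol | C/C(=C\Cc1ccccc1)CCC[C@@H](C)C[C@](C)(CCO)OO
F8 | step 6 | (3R,5R,9E)-3-[(2-methoxypropan-2-yl)peroxy]-3,5,9-trimethyl-11-phenylundec-9-en-1-ol | C/C(=C\Cc1ccccc1)CCC[C@@H](C)C[C@](C)(CCO)OOC(C)(C)OC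
F9 | step 6 | (3R,5R,9E)-3-[(2-methoxypropan-2-yl)peroxy]-3,5,9-trimethyl-11-phenylundec-9-enal | C/C(=C\Cc1ccccc1)CCC[C@@H](C)C[C@](C)(CC=O)OOC(C)(C)OC
F10 | step 6 | 4-{(1E,3R,5R,9E)-3-[(2-methoxypropan-2-yl)peroxy]-3,5,9-trimethyl-11-phenylundeca-1,9-dien-1-yl}morpholine | C/C(=C\Cc1ccccc1)CCC[C@@H](C)C[C@](C)(/C=C/N1CCOCC1)OOC(C)(C)OC
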